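**Assumption:** the target has no stereocentre and no stereogenic double bond, so it is achiral and needs no stereocontrol; BF3·OEt2 in step 1 is counted as a Lewis-acid promoter that is only hydrolysed on work-up.

**Retrosynthetic overview**
1. Target 8 ⇐ aryl silyl ether 7 by O–Si cleavage (last step).
2. 7 ⇐ α-methylstyrene 5 + benzoic acid 6 by allylic C(sp3)–H → C–O benzoyloxylation (key bond: allylic CH2–OBz; the proposed new Pd step).
3. 5 ⇐ o-hydroxyaryl methyl ketone 3 by Wittig methylenation and O-isobutyrylation of the phenoxide 4 in the same flask.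
4. 3 ⇐ 2 by chelation-controlled mono-silylation, which tells the two hydroquinone oxygens apart; 2 ⇐ methylhydroquinone 1 by ortho C-acetylation.
5. No ring is formed; the benzene ring is bought with 1.

**Route**

Step 1
Reactants: 1 2-methylbenzene-1,4-diol (methylhydroquinone)
Product: 2 1-(2,5-dihydroxy-4-methylphenyl)ethan-1-one
Conditions: AcOH, BF3·OEt2 (3 equiv), 95 °C, 3 h; then H2O/NaOAc, 60 °C
Reagents that add atoms: acetic acid, CC(=O)O
Why: Friedel–Crafts C-acylation (BF3-mediated, Fries-type) goes to the one ring position that is ortho to an OH, para to the methyl and not flanked by the methyl, and the o-hydroxyketone is held as a chelate that resists a second acylation.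

Step 2
Reactants: 2 1-(2,5-dihydroxy-4-methylphenyl)ethan-1-one
Product: 3 1-(5-((tert-butyldimethylsilyl)oxy)-2-hydroxy-4-methylphenyl)ethan-1-one
Conditions: TBSCl (1.05 equiv), imidazole (2.2 equiv), DMF, 0 °C → rt
Reagents that add atoms: tert-butyldimethylsilyl chloride, CC(C)(C)[Si](C)(C)Cl
Why: Chemoselective silylation (Corey TBS protection) takes only the free 5-OH next to the methyl, because the 2-OH is locked in a strong hydrogen bond to the acetyl group, and this fixes which oxygen ends up free and which acylated.

Step 3
Reactants: 3 1-(5-((tert-butyldimethylsilyl)oxy)-2-hydroxy-4-methylphenyl)ethan-1-one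
Product: 5 4-((tert-butyldimethylsilyl)oxy)-5-methyl-2-(prop-1-en-2-yl)phenyl 2-methylpropanoate, via 4-silyloxy-2-isopropenyl-5-methylphenol 4 (not isolated)
Conditions: Ph3PCH3Br (2.4 equiv), n-BuLi (2.3 equiv), THF, 0 °C → rt, 12 h; then iPrCOCl (1.5 equiv), DMAP (cat.), 0 °C
Reagents that add atoms: methyltriphenylphosphonium bromide, C[P+](c1ccccc1)(c1ccccc1)c1ccccc1.[Br-]; isobutyryl chloride, CC(C)C(Cl)=O
Why: Wittig methylenation of an o-hydroxyaryl methyl ketone runs on the phenoxide with a second equivalent of ylide, and the lithium phenoxide left in the flask is O-acylated by the acid chloride (nucleophilic acyl substitution), so no aryl ester is ever exposed to the ylide.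

Step 4
Reactants: 5 4-((tert-butyldimethylsilyl)oxy)-5-methyl-2-(prop-1-en-2-yl)phenyl 2-methylpropanoate; 6 benzoic acid (2 equiv)
Product: 7 2-(3-(benzoyloxy)prop-1-en-2-yl)-4-((tert-butyldimethylsilyl)oxy)-5-methylphenyl 2-methylpropanoate
Conditions: Pd(OBz)2 (10 mol%), 1,2-bis(phenylsulfinyl)ethane (10 mol%), 1,4-benzoquinone (2 equiv), iPr2NEt (0.5 equiv), 4 Å MS, 1,4-dioxane, 45 °C, 48–72 h
Reagents that add atoms: none
Why: Proposed new method: a Pd(II) benzoate/bis-sulfoxide catalyst turned over by benzoquinone should bind the 1,1-disubstituted alkene, cleave a C–H bond of the only allylic group (the α-methyl) by carboxylate-assisted deprotonation to give an η3-(2-arylallyl)palladium benzoate, and form the C–O bond by quinone-promoted benzoate attack at an allyl terminus; the two termini are identical CH2 groups, so there is no regio- or E/Z issue, there is no β-hydrogen for diene formation, re-ionisation of the product by Pd(0) is degenerate, and the benzylic ring methyl cannot form a π-allyl; the closest known reaction type is Pd(II)/sulfoxide allylic C–H acyloxylation of monosubstituted terminal olefins (and Pd allylic acetoxylation of simple olefins in neat acetic acid), not shown for a hindered, electron-rich, ortho-acyloxy α-methylstyrene with an aromatic acid in near-stoichiometric amount.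

Step 5
Reactants: 7 2-(3-(benzoyloxy)prop-1-en-2-yl)-4-((tert-butyldimethylsilyl)oxy)-5-methylphenyl 2-methylpropanoate
Product: 8 2-(3-(benzoyloxy)prop-1-en-2-yl)-4-hydroxy-5-methylphenyl 2-methylpropanoate
Conditions: HF·pyridine, pyridine, THF, 0 °C → rt
Reagents that add atoms: none
Why: Fluoride-driven Si–O cleavage (desilylation) under buffered, non-basic conditions frees the phenol without generating phenoxide, so the aryl isobutyrate, the allylic benzoate and the alkene are untouched and no acyl transfer occurs.

**Compound list**
1 | 2-methylbenzene-1,4-diol (methylhydroquinone) | Cc1cc(O)ccc1O | starting material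
2 | 1-(2,5-dihydroxy-4-methylphenyl)ethan-1-one | CC(=O)c1cc(O)c(C)cc1O | intermediate
3 | 1-(5-((tert-butyldimethylsilyl)oxy)-2-hydroxy-4-methylphenyl)ethan-1-one | CC(=O)c1cc(O[Si](C)(C)C(C)(C)C)c(C)cc1O | intermediate
4 | 4-((tert-butyldimethylsilyl)oxy)-5-methyl-2-(prop-1-en-2-yl)phenol (in the flask as its lithium phenoxide) | C=C(C)c1cc(O[Si](C)(C)C(C)(C)C)c(C)cc1O | intermediate
5 | 4-((tert-butyldimethylsilyl)oxy)-5-methyl-2-(prop-1-en-2-yl)phenyl 2-methylpropanoate | C=C(C)c1cc(O[Si](C)(C)C(C)(C)C)c(C)cc1OC(=O)C(C)C | intermediate
6 | benzoic acid | OC(=O)c1ccccc1 | starting material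
7 | 2-(3-(benzoyloxy)prop-1-en-2-yl)-4-((tert-butyldimethylsilyl)oxy)-5-methylphenyl 2-methylpropanoate | C=C(COC(=O)c1ccccc1)c1cc(O[Si](C)(C)C(C)(C)C)c(C)cc1OC(=O)C(C)C | intermediate
8 | 2-(3-(benzoyloxy)prop-1-en-2-yl)-4-hydroxy-5-methylphenyl 2-methylpropanoate | C=C(COC(=O)c1ccccc1)c1cc(O)c(C)cc1OC(=O)C(C)C | target

**Total step count:** 5
**Longest linear sequence:** 5 steps (1 → 2 → 3 → 5 → 7 → 8); benzoic acid 6 enters in step 4.

**Steps most likely to fail**

Step 4 (the proposed new step). The hindered, twisted 1,1-disubstituted alkene may bind Pd(II) poorly, so C–H cleavage could be slow and give low conversion. The fallback uses known chemistry, sets out from 5 and comes back at 7. Allylic hydroxylation of 5 with SeO2 (0.5 equiv)/t-BuOOH in CH2Cl2 at rt (ene reaction then [2,3]-sigmatropic shift at the only allylic position) gives the allylic alcohol 4-((tert-butyldimethylsilyl)oxy)-2-(3-hydroxyprop-1-en-2-yl)-5-methylphenyl 2-methylpropanoate F1. This is benzoylated at once with benzoyl chloride/pyridine at 0 °C, with short contact time to limit aryl-to-alkyl isobutyryl migration, to give 7.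

Step 3. The chelated, deactivated ketone may react sluggishly with the ylide, and the acylation in the same flask may be incomplete. The fallback sets out from 3 and comes back at 5. Addition of MeMgBr (3 equiv, THF, 0 °C) to 3 gives the tertiary carbinol 4-((tert-butyldimethylsilyl)oxy)-2-(2-hydroxypropan-2-yl)-5-methylphenol F2. Mild acid-catalysed dehydration (PPTS cat., toluene, 80 °C) gives phenol 4, this time isolated, which is acylated with iPrCOCl/Et3N/DMAP in CH2Cl2 to give 5.

Step 1. The direct C-acylation of an air-sensitive hydroquinone may give O-acetates, tar or incomplete conversion. The fallback sets out from 1 and comes back at 2. Acetylation of 1 with Ac2O (cat. H2SO4) gives 2-methyl-1,4-phenylene diacetate F3. Fries rearrangement (AlCl3, 3.3 equiv, neat, 120–130 °C, then aqueous HCl) moves one acetyl to the position para to the methyl and hydrolyses the other, giving 2.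

**Further compounds**
F1 | step 4 | 4-((tert-butyldimethylsilyl)oxy)-2-(3-hydroxyprop-1-en-2-yl)-5-methylphenyl 2-methylpropanoate | C=C(CO)c1cc(O[Si](C)(C)C(C)(C)C)c(C)cc1OC(=O)C(C)C
F2 | step 3 | 4-((tert-butyldimethylsilyl)oxy)-2-(2-hydroxypropan-2-yl)-5-methylphenol | CC(C)(O)c1cc(O[Si](C)(C)C(C)(C)C)c(C)cc1O
F3 | step 1 | 2-methyl-1,4-phenylene diacetate | CC(=O)Oc1ccc(OC(C)=O)c(C)c1
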